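## Retrosynthetic overview

1. Target 13 ⇐ C11 aldehyde 11 by a late aldehyde reduction and acetylation; the C1, C7 and C10 esters are already in place, so no lactol is exposed at the labile diene stage.
2. 7β‑O and the C5=C6 alkene ⇐ singlet‑oxygen ene reaction of the Δ6 alkene 9; H‑5β is the only allylic hydrogen, so oxygen lands on C7β.
3. 8α‑OH and the Δ6 alkene ⇐ hydroxyselenation and selenoxide elimination of the genipin C7=C8 alkene (Se on the convex β face, O on C8 from the α face).
4. The C11 oxidation level (CO2Me → CHO, kept as an electron‑withdrawing group that tames the enol ether) and the 1‑O‑isovaleryl/10‑O‑acetyl pattern are set first on genipin.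
5. No ring is formed: the cis‑fused cyclopenta[c]pyran and the C1/C9 stereocentres come from (+)‑genipin.

Assumption: bulk commercial (+)‑genipin is an acceptable chiral‑pool starting material. This route is a design proposal, not a reproduced literature procedure.

Numbering (iridoid): C1 acetal, O2, C3=C4, C5, C6, C7, C8, C9, C10 (CH2 on C8), C11 (carbon on C4). β means the same face as H‑9.

## Route

**Step 1**
Reactants: 1, (+)‑genipin
Product: 2, 1β,10‑bis‑O‑TBS‑genipin (methyl ester retained; H‑5β, H‑9β)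
Conditions: TBSCl (3 equiv), imidazole, DMAP (cat.), DMF, 0 °C → rt
Reagents that add atoms: tert‑butyldimethylsilyl chloride, CC(C)(C)[Si](C)(C)Cl
Why: Double O‑silylation of the primary alcohol and the lactol OH masks both for hydride reduction; no C–O bond at C1 is broken, and any anomer mixture is irrelevant because the silyl acetal is removed in step 4.

**Step 2**
Reactants: 2, bis‑TBS‑genipin
Product: 3, 1β,10‑bis‑O‑TBS C11 alcohol (4‑hydroxymethyl)
Conditions: DIBAL‑H (3 equiv), CH2Cl2, −78 °C; Rochelle salt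
Reagents that add atoms: none
Why: DIBAL 1,2‑reduction of the β‑alkoxyacrylate ester to the allylic alcohol; silyl ethers and the silyl acetal are inert.

**Step 3**
Reactants: 3, C11 alcohol
Product: 4, 1β,10‑bis‑O‑TBS C11 aldehyde (4‑formyl)
Conditions: MnO2 (excess), CH2Cl2, rt
Reagents that add atoms: none
Why: Allylic oxidation with MnO2 gives the β‑alkoxy enal, which keeps C3=C4 deactivated toward electrophiles and can later be reduced in the presence of esters.

**Step 4**
Reactants: 4, bis‑TBS aldehyde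
Product: 5, "genipin‑11‑al" (1β‑hydroxy‑7‑hydroxymethyl‑1,4a,5,7a‑tetrahydrocyclopenta[c]pyran‑4‑carbaldehyde)
Conditions: HF·pyridine, pyridine/THF, 0 °C → rt
Reagents that add atoms: none
Why: Buffered fluoride desilylation avoids base‑induced lactol opening and C9 epimerisation; the lactol settles as the genipin‑type 1β‑OH anomer.

**Step 5**
Reactants: 5, diol aldehyde
Product: 6, 10‑O‑acetyl‑genipin‑11‑al
Conditions: AcCl (1.05 equiv), 2,4,6‑collidine, CH2Cl2, −78 °C
Reagents that add atoms: acetyl chloride, CC(=O)Cl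
Why: Kinetically selective acylation of the primary allylic alcohol over the hindered, less nucleophilic lactol OH.

**Step 6**
Reactants: 6, 10‑acetate
Product: 7, 10‑O‑acetyl‑1β‑O‑isovaleryl‑genipin‑11‑al
Conditions: isovaleryl chloride (1.3 equiv), pyridine, DMAP (cat.), CH2Cl2, 0 °C
Reagents that add atoms: 3‑methylbutanoyl chloride, CC(C)CC(=O)Cl
Why: O‑acylation of the lactol proceeds with retention because the C1–O bond is untouched, and the anomeric effect favours the 1β acylal; this fixes the C1 configuration of the target.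

**Step 7**
Reactants: 7, Δ7 alkene
Product: 8, 7β‑phenylselanyl‑8α‑hydroxy adduct (10‑OAc, 1β‑O‑isovaleryl, 4‑CHO)
Conditions: N‑(phenylseleno)phthalimide (1.2 equiv), H2O (3 equiv), CSA (10 mol %), CH2Cl2, rt
Reagents that add atoms: N‑(phenylseleno)phthalimide, O=C1c2ccccc2C(=O)N1[Se]c1ccccc1 (PhSe); water, O
Why: Anti, Markovnikov hydroxyselenation: PhSe+ adds to the convex β face of C7=C8 and oxygen attacks tertiary C8 from the α face (directly or through the five‑membered acetoxonium of the 10‑OAc, which collapses to the primary acetate), setting C8 as 8α‑OH/8β‑CH2OAc; the formyl‑deactivated C3=C4 is untouched.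

**Step 8**
Reactants: 8, hydroxy selenide
Product: 9, Δ6‑8α‑ol (tertiary allylic alcohol; 10‑OAc, 1β‑O‑isovaleryl, 4‑CHO)
Conditions: mCPBA (1.05 equiv), CH2Cl2, −78 °C; then i‑Pr2NH, → rt
Reagents that add atoms: none (the oxygen put on Se leaves as PhSeOH)
Why: Selenoxide syn‑elimination; the only syn β‑hydrogen is H‑6β and C8 has no hydrogen, so only the C6=C7 alkene forms and C8 is untouched.

**Step 9**
Reactants: 9, Δ6 alkene
Product: 10, 7β,8α‑diol with the C3=C4–C5=C6 diene (10‑OAc, 1β‑O‑isovaleryl, 4‑CHO)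
Conditions: O2, TPP (cat.), hν (white LED), CH2Cl2, 0 °C; then PPh3
Reagents that add atoms: dioxygen, O=O (one oxygen retained after reduction)
Why: Schenck ene reaction: H‑5β is the only allylic hydrogen, so the suprafacial ene places the hydroperoxide on C7 from the β face and moves the alkene to C5=C6; PPh3 reduces OOH to OH, giving 7β‑OH trans to 8α‑OH.

**Step 10**
Reactants: 10, 7β,8α‑diol
Product: 11, 7β‑O‑isovaleryl dienal (1β,7β‑bis‑isovalerate, 8α‑OH, 10‑OAc, 4‑CHO)
Conditions: isovaleric anhydride (1.5 equiv), DMAP (cat.), pyridine, CH2Cl2, 0 °C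
Reagents that add atoms: 3‑methylbutanoic anhydride, CC(C)CC(=O)OC(=O)CC(C)C
Why: Steglich‑type acylation of the secondary allylic alcohol; the tertiary 8‑OH does not react and no stereocentre is affected.

**Step 11**
Reactants: 11, dienal
Product: 12, 11‑hydroxy compound (11‑O‑deacetyl‑10‑acetoxyvaltrathydrin)
Conditions: NaBH4, CeCl3·7H2O, MeOH/THF, −78 → −40 °C
Reagents that add atoms: none
Why: Luche 1,2‑reduction of the aldehyde is chemoselective over the acetate, isovalerates and acylal at low temperature.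

**Step 12**
Reactants: 12, primary allylic alcohol
Product: 13, 10‑acetoxyvaltrathydrin
Conditions: Ac2O, pyridine, DMAP (cat.), CH2Cl2, 0 °C; Et3N‑buffered silica
Reagents that add atoms: acetic anhydride, CC(=O)OC(C)=O
Why: Acetylation of the primary alcohol only; the hindered tertiary 8‑OH stays free, giving the target.

## Compound list

1 | (+)‑Genipin, methyl (1R,4aS,7aS)‑1‑hydroxy‑7‑(hydroxymethyl)‑1,4a,5,7a‑tetrahydrocyclopenta[c]pyran‑4‑carboxylate | COC(=O)C1=CO[C@@H](O)[C@H]2[C@@H]1CC=C2CO | starting material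
2 | 1β,10‑Bis‑O‑TBS‑genipin | COC(=O)C1=CO[C@@H](O[Si](C)(C)C(C)(C)C)[C@H]2[C@@H]1CC=C2CO[Si](C)(C)C(C)(C)C | intermediate
3 | 1β,10‑Bis‑O‑TBS C11 alcohol | OCC1=CO[C@@H](O[Si](C)(C)C(C)(C)C)[C@H]2[C@@H]1CC=C2CO[Si](C)(C)C(C)(C)C | intermediate
4 | 1β,10‑Bis‑O‑TBS C11 aldehyde | O=CC1=CO[C@@H](O[Si](C)(C)C(C)(C)C)[C@H]2[C@@H]1CC=C2CO[Si](C)(C)C(C)(C)C | intermediate
5 | Genipin‑11‑al (1β‑OH, 10‑OH, 4‑CHO) | O=CC1=CO[C@@H](O)[C@H]2[C@@H]1CC=C2CO | intermediate
6 | 10‑O‑Acetyl‑genipin‑11‑al | O=CC1=CO[C@@H](O)[C@H]2[C@@H]1CC=C2COC(C)=O | intermediate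
7 | 10‑O‑Acetyl‑1β‑O‑isovaleryl‑genipin‑11‑al | O=CC1=CO[C@@H](OC(=O)CC(C)C)[C@H]2[C@@H]1CC=C2COC(C)=O | intermediate
8 | 7β‑Phenylselanyl‑8α‑hydroxy adduct | O=CC1=CO[C@@H](OC(=O)CC(C)C)[C@H]2[C@@H]1C[C@H]([Se]c3ccccc3)[C@]2(O)COC(C)=O | intermediate
9 | Δ6‑8α‑Hydroxy‑10‑acetoxy‑1β‑isovaleryloxy aldehyde | O=CC1=CO[C@@H](OC(=O)CC(C)C)[C@H]2[C@@H]1C=C[C@]2(O)COC(C)=O | intermediate
10 | 7β,8α‑Dihydroxy‑Δ3,Δ5‑diene aldehyde | O=CC1=CO[C@@H](OC(=O)CC(C)C)[C@H]2C1=C[C@H](O)[C@]2(O)COC(C)=O | intermediate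
11 | 1β,7β‑Bis‑O‑isovaleryl‑8α‑hydroxy‑10‑acetoxy dienal | O=CC1=CO[C@@H](OC(=O)CC(C)C)[C@H]2C1=C[C@H](OC(=O)CC(C)C)[C@]2(O)COC(C)=O | intermediate
12 | 11‑O‑Deacetyl‑10‑acetoxyvaltrathydrin | OCC1=CO[C@@H](OC(=O)CC(C)C)[C@H]2C1=C[C@H](OC(=O)CC(C)C)[C@]2(O)COC(C)=O | intermediate
13 | 10‑Acetoxyvaltrathydrin, (1S,6S,7R,7aS) in cyclopenta[c]pyran numbering (1β‑O‑iVal, 7β‑O‑iVal, 8α‑OH, H‑9β) | CC(=O)OCC1=CO[C@@H](OC(=O)CC(C)C)[C@H]2C1=C[C@H](OC(=O)CC(C)C)[C@]2(O)COC(C)=O | target

## Summary

Total step count: 12 (11 operations if steps 7 and 8 are telescoped in one pot).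
Longest linear sequence: 12 steps from genipin; the route is fully linear.

Three steps most likely to fail, with fallbacks:

1. **Step 7 (hydroxyselenation).** Risks are attack at C7 instead of C8, the wrong face, or an 8‑O‑acetyl regioisomer from acetoxonium collapse. Fallback: epoxidise C7=C8 of 7 on the convex β face (DMDO), then open at C8 with inversion through the 10‑OAc acetoxonium (acid, wet CH2Cl2) to give the 7β,8α‑diol. Then introduce C5=C6 by oxidising C7 to the ketone, dehydrogenating (IBX or Saegusa) to the Δ5‑7‑one, and reducing with 8‑OH‑directed Me4NBH(OAc)3 to the 7β‑ol, which converges on 10.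

2. **Step 9 (singlet‑oxygen ene).** The cis‑disubstituted cyclopentene may react slowly or over‑oxidise. Fallback: epoxidise C6=C7 syn to the 8α‑OH (VO(acac)2/TBHP) to the 6α,7α‑epoxide, open at C6 with PhSeNa, and eliminate the selenoxide toward H‑5β to give the Δ5‑7α‑ol. Mitsunobu inversion with isovaleric acid (DIAD, PPh3) then gives the 7β‑isovalerate 11 directly.

3. **Step 11 (late hydride reduction).** The acylal or allylic ester may be lost, or conjugate reduction may compete. Fallback: an ester‑level route with no hydride after acylation. Carry 1‑O‑TBS‑10‑O‑acetyl‑genipin (CO2Me retained) through steps 7–9, silylate 7‑OH, reduce with DIBAL (CO2Me → CH2OH, 10‑OAc cleaved), bis‑acetylate C10/C11, remove the silyl groups with HF·pyridine, and bis‑isovalerylate C1/C7. The cost is a brief exposure of the free C1 lactol at the diene stage.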